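Everything rests on making ring A from two non-aromatic pieces: a 3-ethoxy-4-alkylcyclobutenone carrying the C6 side chain, and a prenyl-substituted alkynyl ether whose oxygen is already bonded to the C2 stereocentre. Their benzannulation forms C7–C8, C4a–C8a and C6–C7 in one operation and delivers ring A as the C7 phenol. It exploits the alternating pattern of ring A: oxygen on C5, C7 and C8a, carbon on C6 and C8, hydrogen only on C4a. O1–C2 therefore arrives intact and enantiopure, and ring C is closed afterwards by acylation at C4a. Both stereocentres are set before the coupling, by oxazaborolidine reduction and by allylboration.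

Key step: step 12

Remarks on the chemistry: cyclobutenone 11 is carried as the mixture of C4 epimers, because C4 becomes sp2 in step 12. The primary hydroxyl of the C2–C4 fragment is carried as a trityl ether, because a silyl ether there could migrate to the neighbouring potassium alkoxide in step 10. Borane 14 is assumed to be bought as its pentane solution.

Step 1
Reactants: 1 methyl 4-chloro-4-oxobutanoate; 2 isopropenylmagnesium bromide
Product: 4 methyl 5-methyl-4-oxohex-5-enoate, via isopropenylzinc chloride 3 (not isolated)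
Conditions: 2, ZnCl2, THF, 0 °C; then 1, Pd(PPh3)4 (3 mol %), THF, 0 °C to rt
Reagents that add atoms: isopropenylmagnesium bromide (2), CC(=C)[Mg]Br
Why: Negishi acylation, in which the alkenylzinc chloride formed by transmetalation couples with the acid chloride under Pd(PPh3)4 catalysis and is too mild to attack the methyl ester or to add to the enone product.

Step 2
Reactants: 4 methyl 5-methyl-4-oxohex-5-enoate
Product: 5 methyl (4R)-4-hydroxy-5-methylhex-5-enoate
Conditions: (S)-Me-CBS oxazaborolidine [(S)-1-methyl-3,3-diphenyltetrahydro-1H,3H-pyrrolo[1,2-c][1,3,2]oxazaborole] (0.2 equiv), catecholborane, toluene, −78 °C; MeOH quench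
Reagents that add atoms: none
Why: Corey–Bakshi–Shibata reduction, in which the (S)-oxazaborolidine should treat the isopropenyl group as the large substituent (as with aryl and alkenyl ketones) and deliver hydride to the face that gives the (R)-carbinol, while catecholborane at −78 °C spares the alkene and the ester.

Step 3
Reactants: 5 methyl (4R)-4-hydroxy-5-methylhex-5-enoate
Product: 6 methyl (4R)-5-methyl-4-(triisopropylsilyloxy)hex-5-enoate
Conditions: triisopropylsilyl trifluoromethanesulfonate, 2,6-lutidine, CH2Cl2, −78 to 0 °C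
Reagents that add atoms: triisopropylsilyl trifluoromethanesulfonate, CC(C)[Si](OS(=O)(=O)C(F)(F)F)(C(C)C)C(C)C
Why: Silylation of a secondary allylic alcohol with a silyl triflate is fast at low temperature and should outrun lactonisation of the γ-hydroxy ester.

Step 4
Reactants: 6 methyl (4R)-5-methyl-4-(triisopropylsilyloxy)hex-5-enoate
Product: 7 (4R)-5-methyl-4-(triisopropylsilyloxy)hex-5-enoic acid
Conditions: LiOH, THF/MeOH/H2O, 0 °C to rt; then dilute HCl to pH 4
Reagents that add atoms: LiOH (hydroxide oxygen), [Li+].[OH-]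
Why: Saponification of an unhindered methyl ester should proceed without loss of the bulky secondary silyl ether, and the stereocentre is not enolisable.

Step 5
Reactants: 7 (4R)-5-methyl-4-(triisopropylsilyloxy)hex-5-enoic acid; 8 ethoxyacetylene
Product: 11 3-ethoxy-4-[(2R)-3-methyl-2-(triisopropylsilyloxy)but-3-enyl]cyclobut-2-en-1-one (both C4 epimers), via acid chloride 9 (not isolated), via ketene 10 (not isolated)
Conditions: (COCl)2, DMF (cat.), CH2Cl2, 0 °C to rt, concentrate; then slow addition to 8 (3 equiv), Et3N, Et2O, rt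
Reagents that add atoms: ethoxyacetylene (8), CCOC#C
Why: Dehydrochlorination gives a monoalkylketene that should add to the electron-rich alkyne in a regioselective [2+2] cycloaddition (ketene carbonyl carbon to the unsubstituted alkyne carbon), the standard entry to 4-alkyl-3-ethoxycyclobutenones, and the uncontrolled C4 centre is irrelevant.

Step 6
Reactants: 12 4-hydroxybenzaldehyde
Product: 13 4-(triisopropylsilyloxy)benzaldehyde
Conditions: triisopropylsilyl chloride, imidazole, DMF, rt
Reagents that add atoms: triisopropylsilyl chloride, CC(C)[Si](Cl)(C(C)C)C(C)C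
Why: Standard silylation of a phenol, with the bulky triisopropylsilyl group chosen so that the aryl ether survives KH and n-BuLi later.

Step 7
Reactants: 13 4-(triisopropylsilyloxy)benzaldehyde; 14 (−)-B-allyldiisopinocampheylborane (derived from (+)-α-pinene)
Product: 15 (1S)-1-[4-(triisopropylsilyloxy)phenyl]but-3-en-1-ol
Conditions: 14, Et2O, −78 °C; then ethanolamine, rt
Reagents that add atoms: (−)-B-allyldiisopinocampheylborane (14), C=CCB([C@@H]1C[C@@H]2C[C@H]([C@H]1C)C2(C)C)[C@@H]1C[C@@H]2C[C@H]([C@H]1C)C2(C)C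
Why: Brown allylboration through a closed chair transition state, in which the isopinocampheyl groups direct allyl transfer to the Si face of the aryl aldehyde and should give the (S)-homoallylic alcohol.

Step 8
Reactants: 15 (1S)-1-[4-(triisopropylsilyloxy)phenyl]but-3-en-1-ol
Product: 17 (1S)-1-[4-(triisopropylsilyloxy)phenyl]propane-1,3-diol, via ozonide 16 (not isolated)
Conditions: O3, CH2Cl2, −78 °C (stopped at the end point of an indicator dye); then NaBH4, MeOH, −78 °C to rt
Reagents that add atoms: ozone, [O-][O+]=O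
Why: Ozonolysis of the only alkene followed by borohydride reduction of the ozonide should give the 1,3-diol with the benzylic stereocentre untouched, since the arene reacts far more slowly than a terminal alkene at −78 °C.

Step 9
Reactants: 17 (1S)-1-[4-(triisopropylsilyloxy)phenyl]propane-1,3-diol
Product: 18 (1S)-1-[4-(triisopropylsilyloxy)phenyl]-3-(trityloxy)propan-1-ol
Conditions: trityl chloride, Et3N, 4-(dimethylamino)pyridine (cat.), CH2Cl2, rt
Reagents that add atoms: trityl chloride, ClC(c1ccccc1)(c1ccccc1)c1ccccc1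
Why: Tritylation is selective for the primary hydroxyl on steric grounds and gives an ether that cannot migrate to the neighbouring alkoxide of step 10.

Step 10
Reactants: 18 (1S)-1-[4-(triisopropylsilyloxy)phenyl]-3-(trityloxy)propan-1-ol; 19 trichloroethylene
Product: 22 (E)-1,2-dichlorovinyl ether of 18 (S), via potassium alkoxide 20 (not isolated), via dichloroacetylene 21 (not isolated)
Conditions: KH (2.2 equiv), THF, 0 °C; then 19, −50 °C to rt
Reagents that add atoms: trichloroethylene (19), ClC=C(Cl)Cl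
Why: Addition of the potassium alkoxide to dichloroacetylene generated in situ is the established route to 1,2-dichlorovinyl ethers, and since the C2–O bond is never broken the configuration is retained.

Step 11
Reactants: 22 (E)-1,2-dichlorovinyl ether of 18; 23 prenyl bromide
Product: 26 (S)-5-methylhex-4-en-1-ynyl ether of 18, via chloroethynyl ether 24 (not isolated), via lithium alkynyl ether 25 (not isolated)
Conditions: n-BuLi (2.4 equiv), THF, −78 to −40 °C; then 23, DMPU, −78 to 0 °C; cold NaHCO3 work-up, product kept cold and used the same day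
Reagents that add atoms: prenyl bromide (23), CC(C)=CCBr
Why: Dehydrochlorination followed by chlorine–lithium exchange gives the lithium alkynyl ether, an unhindered acetylide that should be alkylated at the primary carbon of prenyl bromide (SN2) in the presence of DMPU.

Step 12
Reactants: 11 3-ethoxy-4-[(2R)-3-methyl-2-(triisopropylsilyloxy)but-3-enyl]cyclobut-2-en-1-one; 26 (S)-5-methylhex-4-en-1-ynyl ether of 18
Product: 31 3-ethoxy-6-(3-methylbut-2-enyl)-2-[(2R)-3-methyl-2-(triisopropylsilyloxy)but-3-enyl]-5-{(1S)-1-[4-(triisopropylsilyloxy)phenyl]-3-(trityloxy)propoxy}phenol, via vinylketene 27 (not isolated), via alkenylcyclobutenone 28 (not isolated), via dienylketene 29 (not isolated), via cyclohexadienone 30 (not isolated)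
Conditions: 11 (1.5 equiv), degassed toluene, hν (300 nm lamps, Pyrex), 20 °C until 26 is consumed; then 80 °C in the dark
Reagents that add atoms: none
Why: Light-induced 4π electrocyclic opening of 11 gives vinylketene 27, whose carbonyl carbon is attacked by the alkyne carbon of 26 remote from oxygen to close 4-alkenylcyclobutenone 28 (the C7–C4a bond made here is broken again); 28 opens to dienylketene 29, which closes between the ketene carbon (C7) and C6 to cyclohexadienone 30 and tautomerises to phenol 31. The closest known reaction type is the Danheiser benzannulation of cyclobutenones with alkoxyalkynes, including its variant in which the cyclobutenone is opened photochemically. Ring A, the only ring formed, closes by a thermally allowed disrotatory 6π electrocyclisation followed by enolisation. No stereocentre is created: C2 and the side-chain carbinol are spectators whose C–O bonds are never broken, and C4 of 11 becomes sp2. The step needs regiocontrol (prenyl between C7–OH and O1, the silyloxy chain between C7–OH and C5–OEt, hydrogen at C4a), which the polarity of the ketene–ynol ether addition dictates, and chemoselectivity for the alkyne over the three alkenes, which its much higher nucleophilicity secures. It also needs the benzylic secondary alkynyl ether to be consumed before it fragments (retro-ene loss of the styrene) or rearranges, which is why the ketene is generated by light at 20 °C with 11 in excess and heat is applied only after the oxygen has become part of a vinylogous ester.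

Step 13
Reactants: 31 ring-A phenol (free C7–OH)
Product: 32 C7 tert-butyldimethylsilyl ether of 31
Conditions: tert-butyldimethylsilyl chloride, imidazole, DMF, rt to 40 °C
Reagents that add atoms: tert-butyldimethylsilyl chloride, CC(C)(C)[Si](C)(C)Cl
Why: Silylation of the electron-rich C7 phenol, which would not survive the oxidant of step 15, should proceed because both ortho substituents are primary alkyl groups.

Step 14
Reactants: 32 C7 tert-butyldimethylsilyl ether of 31
Product: 33 primary alcohol (trityl group of 32 removed)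
Conditions: 10-camphorsulfonic acid (0.1 equiv), MeOH/CH2Cl2, 0 °C to rt
Reagents that add atoms: none
Why: Acid-catalysed methanolysis of the trityl ether through the stabilised trityl cation should free the primary alcohol while the aryl silyl ethers, the secondary triisopropylsilyl ether and the benzylic aryl ether stay intact.

Step 15
Reactants: 33 primary alcohol
Product: 35 (3S)-3-aryloxy-3-[4-(triisopropylsilyloxy)phenyl]propanoic acid (aryl = ring A of 32), via aldehyde 34 (not isolated)
Conditions: TEMPO (2,2,6,6-tetramethylpiperidin-1-oxyl, 0.2 equiv), PhI(OAc)2 (2.5 equiv), CH2Cl2/MeCN/H2O, rt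
Reagents that add atoms: water, O
Why: Oxoammonium (TEMPO) oxidation with (diacetoxyiodo)benzene as terminal oxidant takes a primary alcohol through the aldehyde hydrate to the acid under near-neutral conditions that tolerate trisubstituted alkenes and silyl ethers, and it avoids isolating the β-aryloxy aldehyde.

Step 16
Reactants: 35 (3S)-3-aryloxy-3-arylpropanoic acid
Product: 37 (2S)-7-(tert-butyldimethylsilyloxy)-5-ethoxy-6-[(2R)-3-methyl-2-(triisopropylsilyloxy)but-3-enyl]-8-(3-methylbut-2-enyl)-2-[4-(triisopropylsilyloxy)phenyl]chroman-4-one, via acid chloride 36 (not isolated)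
Conditions: (COCl)2, DMF (cat.), 2,6-di-tert-butyl-4-methylpyridine (2.5 equiv), CH2Cl2, 0 °C; then SnCl4 (1.1 equiv), −78 °C; NaHCO3 quench at −78 °C
Reagents that add atoms: none
Why: Intramolecular Friedel–Crafts acylation closing the six-membered ring C onto C4a, the only unsubstituted position (ortho to two oxygens and para to the third), should occur at −78 °C on so electron-rich a ring, with the hindered pyridine removing HCl so that the benzylic C2–O1 bond and the alkenes do not meet protic acid.

Step 17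
Reactants: 37 5-ethoxyflavanone
Product: 38 (2S)-7-(tert-butyldimethylsilyloxy)-5-hydroxy-6-[(2R)-3-methyl-2-(triisopropylsilyloxy)but-3-enyl]-8-(3-methylbut-2-enyl)-2-[4-(triisopropylsilyloxy)phenyl]chroman-4-one
Conditions: MgI2·OEt2 (4 equiv), toluene/Et2O, 60 °C; cold dilute HCl work-up
Reagents that add atoms: none
Why: Chelation of magnesium between the C4 carbonyl and O5 activates only that ether for SN2 attack of iodide on the ethyl group, a known selective dealkylation of alkoxy groups peri to a carbonyl that should leave the alkenes alone.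

Step 18
Reactants: 38 5-hydroxyflavanone tris(silyl ether)
Product: 39 (2S)-5,7-dihydroxy-6-[(2R)-2-hydroxy-3-methylbut-3-enyl]-2-(4-hydroxyphenyl)-8-(3-methylbut-2-enyl)chroman-4-one (target)
Conditions: HF·pyridine (excess), pyridine/THF, 0 °C to rt
Reagents that add atoms: none
Why: Fluoride-driven cleavage of the three silyl ethers under non-basic conditions should free the two phenols and the allylic alcohol without opening the flavanone to its chalcone, so C2 is not epimerised.

Compound list
1 | methyl 4-chloro-4-oxobutanoate | COC(=O)CCC(Cl)=O | starting material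
2 | isopropenylmagnesium bromide | CC(=C)[Mg]Br | starting material
3 | isopropenylzinc chloride | CC(=C)[Zn]Cl | intermediate
4 | methyl 5-methyl-4-oxohex-5-enoate | COC(=O)CCC(=O)C(C)=C | intermediate
5 | methyl (4R)-4-hydroxy-5-methylhex-5-enoate | COC(=O)CC[C@@H](O)C(C)=C | intermediate
6 | methyl (4R)-5-methyl-4-(triisopropylsilyloxy)hex-5-enoate | COC(=O)CC[C@@H](O[Si](C(C)C)(C(C)C)C(C)C)C(C)=C | intermediate
7 | (4R)-5-methyl-4-(triisopropylsilyloxy)hex-5-enoic acid | OC(=O)CC[C@@H](O[Si](C(C)C)(C(C)C)C(C)C)C(C)=C | intermediate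
8 | ethoxyacetylene | CCOC#C | starting material
9 | (4R)-5-methyl-4-(triisopropylsilyloxy)hex-5-enoyl chloride | ClC(=O)CC[C@@H](O[Si](C(C)C)(C(C)C)C(C)C)C(C)=C | intermediate
10 | (4R)-5-methyl-4-(triisopropylsilyloxy)hexa-1,5-dien-1-one (ketene) | O=C=CC[C@@H](O[Si](C(C)C)(C(C)C)C(C)C)C(C)=C | intermediate
11 | 3-ethoxy-4-[(2R)-3-methyl-2-(triisopropylsilyloxy)but-3-enyl]cyclobut-2-en-1-one, both C4 epimers | CCOC1=CC(=O)C1C[C@@H](O[Si](C(C)C)(C(C)C)C(C)C)C(C)=C | intermediate
12 | 4-hydroxybenzaldehyde | O=Cc1ccc(O)cc1 | starting material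
13 | 4-(triisopropylsilyloxy)benzaldehyde | O=Cc1ccc(O[Si](C(C)C)(C(C)C)C(C)C)cc1 | intermediate
14 | (−)-B-allyldiisopinocampheylborane | C=CCB([C@@H]1C[C@@H]2C[C@H]([C@H]1C)C2(C)C)[C@@H]1C[C@@H]2C[C@H]([C@H]1C)C2(C)C | starting material
15 | (1S)-1-[4-(triisopropylsilyloxy)phenyl]but-3-en-1-ol | C=CC[C@H](O)c1ccc(O[Si](C(C)C)(C(C)C)C(C)C)cc1 | intermediate
16 | (1S)-2-(1,2,4-trioxolan-3-yl)-1-[4-(triisopropylsilyloxy)phenyl]ethanol (ozonide, ring carbon unassigned) | O[C@@H](CC1OCOO1)c1ccc(O[Si](C(C)C)(C(C)C)C(C)C)cc1 | intermediate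
17 | (1S)-1-[4-(triisopropylsilyloxy)phenyl]propane-1,3-diol | OCC[C@H](O)c1ccc(O[Si](C(C)C)(C(C)C)C(C)C)cc1 | intermediate
18 | (1S)-1-[4-(triisopropylsilyloxy)phenyl]-3-(trityloxy)propan-1-ol | O[C@@H](CCOC(c1ccccc1)(c1ccccc1)c1ccccc1)c1ccc(O[Si](C(C)C)(C(C)C)C(C)C)cc1 | intermediate
19 | trichloroethylene | ClC=C(Cl)Cl | starting material
20 | potassium alkoxide of 18 | [K+].[O-][C@@H](CCOC(c1ccccc1)(c1ccccc1)c1ccccc1)c1ccc(O[Si](C(C)C)(C(C)C)C(C)C)cc1 | intermediate
21 | dichloroacetylene | ClC#CCl | intermediate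
22 | (E)-1,2-dichlorovinyl ether of 18 (S) | Cl/C=C(/Cl)O[C@@H](CCOC(c1ccccc1)(c1ccccc1)c1ccccc1)c1ccc(O[Si](C(C)C)(C(C)C)C(C)C)cc1 | intermediate
23 | prenyl bromide (1-bromo-3-methylbut-2-ene) | CC(C)=CCBr | starting material
24 | chloroethynyl ether of 18 (S) | ClC#CO[C@@H](CCOC(c1ccccc1)(c1ccccc1)c1ccccc1)c1ccc(O[Si](C(C)C)(C(C)C)C(C)C)cc1 | intermediate
25 | lithium alkynyl ether (2-lithioethynyl ether of 18, S) | [Li]C#CO[C@@H](CCOC(c1ccccc1)(c1ccccc1)c1ccccc1)c1ccc(O[Si](C(C)C)(C(C)C)C(C)C)cc1 | intermediate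
26 | 5-methylhex-4-en-1-ynyl ether of 18 (S) | CC(C)=CCC#CO[C@@H](CCOC(c1ccccc1)(c1ccccc1)c1ccccc1)c1ccc(O[Si](C(C)C)(C(C)C)C(C)C)cc1 | intermediate
27 | (6R)-3-ethoxy-7-methyl-6-(triisopropylsilyloxy)octa-1,3,7-trien-1-one (vinylketene; C3=C4 drawn as expected from outward rotation) | O=C=C/C(OCC)=C/C[C@@H](O[Si](C(C)C)(C(C)C)C(C)C)C(C)=C | intermediate
28 | 4-alkenylcyclobut-2-enone: C2 prenyl, C3 O-[(1S)-1-aryl-3-(trityloxy)propyl], C4 the 2-ethoxyalkenyl chain of 27 (ring C4 unassigned) | O=C3C(CC=C(C)C)=C(O[C@@H](CCOC(c1ccccc1)(c1ccccc1)c1ccccc1)c1ccc(O[Si](C(C)C)(C(C)C)C(C)C)cc1)C3/C(OCC)=C/C[C@@H](O[Si](C(C)C)(C(C)C)C(C)C)C(C)=C | intermediate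
29 | dienylketene from 4π opening of 28 | O=C=C(CC=C(C)C)/C(O[C@@H](CCOC(c1ccccc1)(c1ccccc1)c1ccccc1)c1ccc(O[Si](C(C)C)(C(C)C)C(C)C)cc1)=C\C(OCC)=C\C[C@@H](O[Si](C(C)C)(C(C)C)C(C)C)C(C)=C | intermediate
30 | cyclohexa-2,4-dienone from 6π closure of 29 (ring sp3 carbon unassigned) | O=C3C(CC=C(C)C)=C(O[C@@H](CCOC(c1ccccc1)(c1ccccc1)c1ccccc1)c1ccc(O[Si](C(C)C)(C(C)C)C(C)C)cc1)C=C(OCC)C3C[C@@H](O[Si](C(C)C)(C(C)C)C(C)C)C(C)=C | intermediate
31 | 3-ethoxy-6-(3-methylbut-2-enyl)-2-[(2R)-3-methyl-2-(triisopropylsilyloxy)but-3-enyl]-5-{(1S)-1-[4-(triisopropylsilyloxy)phenyl]-3-(trityloxy)propoxy}phenol | C=C(C)[C@H](O[Si](C(C)C)(C(C)C)C(C)C)Cc1c(O)c(CC=C(C)C)c(O[C@@H](CCOC(c2ccccc2)(c2ccccc2)c2ccccc2)c2ccc(O[Si](C(C)C)(C(C)C)C(C)C)cc2)cc1OCC | intermediate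
32 | tert-butyldimethylsilyl ether of phenol 31 | C=C(C)[C@H](O[Si](C(C)C)(C(C)C)C(C)C)Cc1c(O[Si](C)(C)C(C)(C)C)c(CC=C(C)C)c(O[C@@H](CCOC(c2ccccc2)(c2ccccc2)c2ccccc2)c2ccc(O[Si](C(C)C)(C(C)C)C(C)C)cc2)cc1OCC | intermediate
33 | (3S)-3-aryloxy-3-[4-(triisopropylsilyloxy)phenyl]propan-1-ol (32 without trityl) | C=C(C)[C@H](O[Si](C(C)C)(C(C)C)C(C)C)Cc1c(O[Si](C)(C)C(C)(C)C)c(CC=C(C)C)c(O[C@@H](CCO)c2ccc(O[Si](C(C)C)(C(C)C)C(C)C)cc2)cc1OCC | intermediate
34 | corresponding (3S)-propanal | C=C(C)[C@H](O[Si](C(C)C)(C(C)C)C(C)C)Cc1c(O[Si](C)(C)C(C)(C)C)c(CC=C(C)C)c(O[C@@H](CC=O)c2ccc(O[Si](C(C)C)(C(C)C)C(C)C)cc2)cc1OCC | intermediate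
35 | corresponding (3S)-propanoic acid | C=C(C)[C@H](O[Si](C(C)C)(C(C)C)C(C)C)Cc1c(O[Si](C)(C)C(C)(C)C)c(CC=C(C)C)c(O[C@@H](CC(=O)O)c2ccc(O[Si](C(C)C)(C(C)C)C(C)C)cc2)cc1OCC | intermediate
36 | corresponding (3S)-propanoyl chloride | C=C(C)[C@H](O[Si](C(C)C)(C(C)C)C(C)C)Cc1c(O[Si](C)(C)C(C)(C)C)c(CC=C(C)C)c(O[C@@H](CC(=O)Cl)c2ccc(O[Si](C(C)C)(C(C)C)C(C)C)cc2)cc1OCC | intermediate
37 | (2S)-7-(tert-butyldimethylsilyloxy)-5-ethoxy-6-[(2R)-3-methyl-2-(triisopropylsilyloxy)but-3-enyl]-8-(3-methylbut-2-enyl)-2-[4-(triisopropylsilyloxy)phenyl]chroman-4-one | C=C(C)[C@H](O[Si](C(C)C)(C(C)C)C(C)C)Cc1c(O[Si](C)(C)C(C)(C)C)c(CC=C(C)C)c2c(c1OCC)C(=O)C[C@@H](c1ccc(O[Si](C(C)C)(C(C)C)C(C)C)cc1)O2 | intermediate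
38 | (2S)-7-(tert-butyldimethylsilyloxy)-5-hydroxy analogue of 37 | C=C(C)[C@H](O[Si](C(C)C)(C(C)C)C(C)C)Cc1c(O[Si](C)(C)C(C)(C)C)c(CC=C(C)C)c2c(c1O)C(=O)C[C@@H](c1ccc(O[Si](C(C)C)(C(C)C)C(C)C)cc1)O2 | intermediate
39 | (2S)-5,7-dihydroxy-6-[(2R)-2-hydroxy-3-methylbut-3-enyl]-2-(4-hydroxyphenyl)-8-(3-methylbut-2-enyl)chroman-4-one | C=C(C)[C@H](O)Cc1c(O)c(CC=C(C)C)c2c(c1O)C(=O)C[C@@H](c1ccc(O)cc1)O2 | target

Total step count: 18 (steps 1–5 for the cyclobutenone, steps 6–11 for the alkynyl ether, step 12 for the coupling, steps 13–18 for the endgame).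
Longest linear sequence: 13 steps (12 to 39, steps 6–18).

Steps most likely to fail

1. Step 12. What may go wrong: photolytic side reactions of the aryl ethers, or rearrangement and retro-ene fragmentation of alkynyl ether 26 outpacing its capture by the ketene. The fallback generates the same vinylketene without light or heat by 1,4-dehydrochlorination of a 3-ethoxy-2-enoyl chloride. It sets out from acid chloride 9 (made from 7 as in step 5) and from 26. Acylation of the lithium enolate of ethyl acetate (LiN(SiMe3)2, THF, −78 °C) with 9 should give β-keto ester ethyl (6R)-7-methyl-3-oxo-6-(triisopropylsilyloxy)oct-7-enoate F1. Triethyl orthoformate with catalytic acid in ethanol should convert it into the (E)-3-ethoxy enoate F2. Hydrolysis with KOH in aqueous ethanol, with careful acidification to pH 4, gives the enoic acid F3, and oxalyl chloride gives its acid chloride F4. Slow addition of F4 to 26 and Et3N in CH2Cl2 at 0 °C should form 27 in the presence of the alkyne, so that 28 is produced cold. Warming to 80 °C then takes 28 through 29 and 30, and the fallback comes back to the route at 31.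

2. Step 16. What may go wrong: ionisation of the benzylic C2–O1 bond or protonation of an alkene under the Lewis acid, with loss of the aryl ether or erosion of the C2 configuration. The fallback closes ring C by an anionic Parham-type cyclisation in place of electrophilic acylation. It sets out from acid 35. Coupling with N,O-dimethylhydroxylamine hydrochloride (EDC, N-methylmorpholine, CH2Cl2) gives the Weinreb amide F5. N-Bromosuccinimide in CH2Cl2 at −78 °C should brominate the single free ring position to give the C4a bromide F6. t-BuLi (2 equiv, THF, −100 °C) effects bromine–lithium exchange to the aryllithium F7, which adds to the amide carbonyl and on work-up gives 37, where the route is rejoined.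

3. Step 11. What may go wrong: attack of the acetylide at the tertiary end of prenyl bromide (SN2′), or alkylation so slow that the alkynyl ether decomposes during it. The fallback introduces an allyl group, which has no such ambiguity, and turns it into prenyl once ring A exists. It sets out from lithium alkynyl ether 25. Allyl bromide should give the allyl-substituted alkynyl ether F8. Benzannulation with 11 under the conditions of step 12 passes through 27, the alkenylcyclobutenone F9, the dienylketene F10 and the cyclohexadienone F11 to the C8-allyl phenol F12. Cross-metathesis of F12 with 2-methyl-2-butene (second-generation Grubbs catalyst, CH2Cl2, 40 °C), in which the hindered 1,1-disubstituted isopropenyl group is expected not to take part, gives 31, where the route is rejoined.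

Further compounds
F1 | step 12 | ethyl (6R)-7-methyl-3-oxo-6-(triisopropylsilyloxy)oct-7-enoate | CCOC(=O)CC(=O)CC[C@@H](O[Si](C(C)C)(C(C)C)C(C)C)C(C)=C
F2 | step 12 | ethyl (2E,6R)-3-ethoxy-7-methyl-6-(triisopropylsilyloxy)octa-2,7-dienoate | CCOC(=O)/C=C(OCC)\CC[C@@H](O[Si](C(C)C)(C(C)C)C(C)C)C(C)=C
F3 | step 12 | (2E,6R)-3-ethoxy-7-methyl-6-(triisopropylsilyloxy)octa-2,7-dienoic acid | OC(=O)/C=C(OCC)\CC[C@@H](O[Si](C(C)C)(C(C)C)C(C)C)C(C)=C
F4 | step 12 | (2E,6R)-3-ethoxy-7-methyl-6-(triisopropylsilyloxy)octa-2,7-dienoyl chloride | ClC(=O)/C=C(OCC)\CC[C@@H](O[Si](C(C)C)(C(C)C)C(C)C)C(C)=C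
F5 | step 16 | N-methoxy-N-methylamide of acid 35 | C=C(C)[C@H](O[Si](C(C)C)(C(C)C)C(C)C)Cc1c(O[Si](C)(C)C(C)(C)C)c(CC=C(C)C)c(O[C@@H](CC(=O)N(C)OC)c2ccc(O[Si](C(C)C)(C(C)C)C(C)C)cc2)cc1OCC
F6 | step 16 | C4a-bromo derivative of F5 | C=C(C)[C@H](O[Si](C(C)C)(C(C)C)C(C)C)Cc1c(O[Si](C)(C)C(C)(C)C)c(CC=C(C)C)c(O[C@@H](CC(=O)N(C)OC)c2ccc(O[Si](C(C)C)(C(C)C)C(C)C)cc2)c(Br)c1OCC
F7 | step 16 | C4a-lithio derivative of F5 | C=C(C)[C@H](O[Si](C(C)C)(C(C)C)C(C)C)Cc1c(O[Si](C)(C)C(C)(C)C)c(CC=C(C)C)c(O[C@@H](CC(=O)N(C)OC)c2ccc(O[Si](C(C)C)(C(C)C)C(C)C)cc2)c([Li])c1OCC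
F8 | step 11 | pent-4-en-1-ynyl ether of 18 (S) | C=CCC#CO[C@@H](CCOC(c1ccccc1)(c1ccccc1)c1ccccc1)c1ccc(O[Si](C(C)C)(C(C)C)C(C)C)cc1
F9 | step 11 | 2-allyl analogue of alkenylcyclobutenone 28 | O=C3C(CC=C)=C(O[C@@H](CCOC(c1ccccc1)(c1ccccc1)c1ccccc1)c1ccc(O[Si](C(C)C)(C(C)C)C(C)C)cc1)C3/C(OCC)=C/C[C@@H](O[Si](C(C)C)(C(C)C)C(C)C)C(C)=C
F10 | step 11 | allyl analogue of dienylketene 29 | O=C=C(CC=C)/C(O[C@@H](CCOC(c1ccccc1)(c1ccccc1)c1ccccc1)c1ccc(O[Si](C(C)C)(C(C)C)C(C)C)cc1)=C\C(OCC)=C\C[C@@H](O[Si](C(C)C)(C(C)C)C(C)C)C(C)=C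
F11 | step 11 | allyl analogue of cyclohexadienone 30 | O=C3C(CC=C)=C(O[C@@H](CCOC(c1ccccc1)(c1ccccc1)c1ccccc1)c1ccc(O[Si](C(C)C)(C(C)C)C(C)C)cc1)C=C(OCC)C3C[C@@H](O[Si](C(C)C)(C(C)C)C(C)C)C(C)=C
F12 | step 11 | C8-allyl analogue of phenol 31 | C=C(C)[C@H](O[Si](C(C)C)(C(C)C)C(C)C)Cc1c(O)c(CC=C)c(O[C@@H](CCOC(c2ccccc2)(c2ccccc2)c2ccccc2)c2ccc(O[Si](C(C)C)(C(C)C)C(C)C)cc2)cc1OCC
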